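Don't judge a recipe by its side product at one clock time: that figure mixes how fast a run goes with where its substrate goes. At 120 s the spring run holds 21.9 % side product against 12.9 % in the dusk run, yet side product is 43.4 % of the substrate reacted in spring and 43.1 % in dusk.

| flask | substrate | partner | second reagent | third reagent | remark | time |
|---|---|---|---|---|---|---|
| dusk | 0.31 M | 0.20 M | 0.217 M | 0.372 M | run made earlier |  |
| dawn | 0.31 M | 0.81 M | 0.217 M | 0.372 M | run made earlier |  |
| spring | 0.31 M | 0.403 M | 0.43 M | 0.372 M | run made earlier |  |
| flask | 0.31 M | 0.403 M | 0.217 M | 0.372 M |  | 2.0 min |

| run | time / s | substrate / % | target / % | side product / % |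
|---|---|---|---|---|
| dusk | 10.0 | 96.5 | 0 | 1.8 |
| dusk | 20.0 | 93.7 | 0.9 | 2.8 |
| dusk | 30.0 | 91.0 | 0.7 | 4.8 |
| dusk | 60.0 | 82.3 | 4.2 | 7.9 |
| dusk | 120 | 70.1 | 10.5 | 12.9 |
| dawn | 10.0 | 91.3 | 0 | 1.9 |
| dawn | 20.0 | 84.2 | 0.7 | 1.4 |
| dawn | 30.0 | 76.2 | 3.8 | 3.7 |
| dawn | 60.0 | 59.4 | 13.5 | 6.0 |
| dawn | 120 | 38.7 | 31.4 | 8.0 |
| spring | 10.0 | 93.9 | 0.4 | 2.4 |
| spring | 20.0 | 87.1 | 0.9 | 5.8 |
| spring | 30.0 | 81.7 | 4.5 | 8.0 |
| spring | 60.0 | 67.9 | 11.1 | 13.3 |
| spring | 120 | 49.5 | 23.4 | 21.9 |

(each reading ± 0.5 percentage points)

- the analysis behind the earlier runs scatters by 0.5 percentage points, standard deviation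
- the reaction counts as stopped when no species that holds the substrate changes by six tenths of a point or more over the second half of the time

- why nothing more happens at 2.0 min, or that something still does (the partner has run out first / all of the substrate has reacted / it is still moving / the second reagent has run out first / the third reagent has run out first)
- how much of the substrate has reacted by 2.0 min
- how much target there is at 2.0 min, in percent of the substrate charged
- how much side product there is at 2.0 min, in percent of the substrate charged

You have to choose the charge of the next run: the recipe's 0.217 M of second reagent, or spring's 0.43 M. Dawn, with more partner than dusk, lost substrate faster, and spring, with more second reagent and also more partner than dusk, made more side product than dusk. So suppose two parallel losses, each first order in substrate, one with second reagent and one with partner. Divide one rate by the other and substrate and time drop out: substrate lost by the partner way, per side product formed, equals a constant S times partner over second reagent.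

Take the readings at 120 s, with charges standing in for amounts that drift. S then reads 1.43 in dusk, 1.78 in dawn and 1.39 in spring. Their mean, S = 1.54, is the selectivity factor. The share of reacted substrate going to side product is then one over one plus S times partner over second reagent, which for the recipe is 26.0 %, and with spring's 0.43 M of second reagent 41.0 %. So I would charge the recipe as written, at 0.217 M.

The forecast says it is still moving, with 42.5 % reacted, 19 % target and 11 % side product, since “Substrate is still falling and no reagent is exhausted”. My share on its conversion gives 11.1 % side product.

The flask at 2.0 min: it is still moving, with 42.1 % reacted, 19.4 % target and 10.9 % side product, so side product took 25.9 % of what reacted.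

substrate + second reagent → side product (k = 0.00710 M⁻¹ s⁻¹); substrate + partner → intermediate A (k = 0.00970 M⁻¹ s⁻¹); second reagent + intermediate A → intermediate B (k = 0.160 M⁻¹ s⁻¹); third reagent + intermediate B → target (k = 0.220 M⁻¹ s⁻¹) With 76 % of the partner and 53 % of the second reagent left at that time, S puts the partner way at 4.10 times the side-product way, against 2.85 at the start. For the neighbour flask with 0.87 M of second reagent, S gives a share of 58.4 %, and that flask holds 39.7 % side product out of 65.2 % reacted, which is 60.9 %.

The earlier runs and the new flask come from a simulation on assumed constants, noise included.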